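The two aryl–CH2 bonds, C8–CH2 on ring A and C5'–CH2 on ring B, are traced back to allyl ethers on O5 and O4'. The feature used is positional. C8 lies para to O5, which sits next to the C4 carbonyl, and C5' is the only open carbon ortho to O4'. Heating the precursor with Eu(fod)3 relays the 5-O-prenyl group O5→C6→C8 and moves the 4'-O-(1,1-dimethylallyl) group to C5' in one operation. The precursor is an (S)-flavanone with these two ethers and MOM groups on O7 and O3'. It is assembled in a single enantioselective rhodium-catalysed 1,4-addition of an arylboronic acid to a chromone.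

Key step: step 9

Assumption: the (S)-configured biaryl bisphosphine is taken to send the aryl group to the same face of the chromone as it does with 2-cyclohexenone, which corresponds to (2S); if a test run shows the opposite sense, the (R)-ligand is used.

Step 1
Reactants: 1 5,7-dihydroxy-4H-chromen-4-one
Product: 2 5-hydroxy-7-(methoxymethoxy)-4H-chromen-4-one
Conditions: MOMCl (1.1 equiv), K2CO3 (1.5 equiv), acetone, 0 °C to rt
Reagents that add atoms: chloromethyl methyl ether (MOMCl), COCCl
Why: Williamson-type O-alkylation with an α-chloro ether should touch only O7, because the 7-OH is the acidic vinylogous acid whereas the 5-OH is held in a hydrogen bond to the C4 carbonyl and is not engaged by K2CO3 under these conditions.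

Step 2
Reactants: 2 5-hydroxy-7-(methoxymethoxy)-4H-chromen-4-one; 3 prenyl bromide (1-bromo-3-methylbut-2-ene)
Product: 4 7-(methoxymethoxy)-5-(3-methylbut-2-enyloxy)-4H-chromen-4-one
Conditions: K2CO3 (3 equiv), DMF, 40 °C
Reagents that add atoms: none
Why: Williamson ether synthesis (SN2 at the primary allylic bromide) should work because the chelated 5-OH is the only acidic site left, excess carbonate in a dipolar solvent breaks the chelate, and dry carbonate does not attack C2 of the achiral pyrone.

Step 3
Reactants: 5 catechol (benzene-1,2-diol)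
Product: 6 2-(methoxymethoxy)phenol
Conditions: 5 (1.5 equiv), MOMCl (1.0 equiv), K2CO3 (1.1 equiv), acetone, 0 °C to rt, N2
Reagents that add atoms: chloromethyl methyl ether (MOMCl), COCCl
Why: Williamson-type mono-O-alkylation under substrate excess should favour the monoether, since one equivalent of MOMCl meets a surplus of cheap catechol and the unreacted diol is washed out with water.

Step 4
Reactants: 6 2-(methoxymethoxy)phenol
Product: 7 4-bromo-2-(methoxymethoxy)phenol
Conditions: NBS (1.0 equiv), MeCN, −10 °C to 0 °C, dark
Reagents that add atoms: N-bromosuccinimide (NBS), O=C1CCC(=O)N1Br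
Why: In this electrophilic aromatic bromination the free OH is the stronger donor and should direct bromine to its para carbon C4, which fixes which catechol oxygen lies para to the future C1', while the neutral medium spares the acetal.

Step 5
Reactants: 7 4-bromo-2-(methoxymethoxy)phenol; 8 3-chloro-3-methylbut-1-yne
Product: 9 4-bromo-2-(methoxymethoxy)-1-(2-methylbut-3-yn-2-yloxy)benzene
Conditions: DBU (1.3 equiv), CuCl2·2H2O (1 mol %), MeCN, 0 °C
Reagents that add atoms: none
Why: In this copper-catalysed propargylic substitution the copper acetylide of 8 ionises to a stabilised tertiary propargyl cation that the phenoxide captures on oxygen, and the MOM acetal, unlike a silyl or acyl group, cannot migrate to the neighbouring phenoxide, so the O-regiochemistry set in step 4 is kept.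

Step 6
Reactants: 9 4-bromo-2-(methoxymethoxy)-1-(2-methylbut-3-yn-2-yloxy)benzene
Product: 10 4-bromo-2-(methoxymethoxy)-1-(2-methylbut-3-en-2-yloxy)benzene
Conditions: H2 (1 atm), Pd/CaCO3 poisoned with Pb(OAc)2 (5 wt % Pd), quinoline, EtOAc, rt
Reagents that add atoms: none
Why: Lindlar semihydrogenation should stop at the vinyl group because the poisoned palladium surface releases the alkene before further uptake, and at 1 atm and room temperature it leaves the aryl bromide, the acetal and the allylic C–O bond alone.

Step 7
Reactants: 10 4-bromo-2-(methoxymethoxy)-1-(2-methylbut-3-en-2-yloxy)benzene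
Product: 13 [3-(methoxymethoxy)-4-(2-methylbut-3-en-2-yloxy)phenyl]boronic acid, via aryllithium 11 (not isolated), via lithium aryltriisopropoxyborate 12 (not isolated)
Conditions: B(Oi-Pr)3 (1.5 equiv), n-BuLi (1.1 equiv), THF, −78 °C; then aq NH4Cl, 0 °C
Reagents that add atoms: triisopropyl borate, CC(C)OB(OC(C)C)OC(C)C; water, O
Why: In this bromine–lithium exchange with electrophilic borylation, exchange at −78 °C is far faster than MOM-directed ortho-lithiation, the borate already in the flask traps 11 at once as 12, and buffered hydrolysis spares the acetal and the tertiary allyl ether.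

Step 8
Reactants: 4 7-(methoxymethoxy)-5-(3-methylbut-2-enyloxy)-4H-chromen-4-one; 13 [3-(methoxymethoxy)-4-(2-methylbut-3-en-2-yloxy)phenyl]boronic acid
Product: 14 (S)-7-(methoxymethoxy)-2-[3-(methoxymethoxy)-4-(2-methylbut-3-en-2-yloxy)phenyl]-5-(3-methylbut-2-enyloxy)chroman-4-one
Conditions: [Rh(OH)(cod)]2 (1.5 mol %), (S)-MeO-F12-BIPHEP [(S)-6,6'-dimethoxy-2,2'-bis[bis(3,4,5-trifluorophenyl)phosphino]-1,1'-biphenyl, 3.6 mol %], 13 (1.5 equiv), toluene/H2O 10:1, 25–30 °C
Reagents that add atoms: none
Why: In this Hayashi–Miyaura asymmetric 1,4-addition, a reaction type established for chromones, the aryl-rhodium species inserts the C2=C3 bond inside the chiral pocket of the electron-poor (S)-bisphosphine, which should expose the Re face of C2 and so set (2S), and hydrolysis of the rhodium enolate at room temperature avoids β-aryloxide loss, opening of ring C and a premature Claisen shift.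

Step 9
Reactants: 14 (S)-7-(methoxymethoxy)-2-[3-(methoxymethoxy)-4-(2-methylbut-3-en-2-yloxy)phenyl]-5-(3-methylbut-2-enyloxy)chroman-4-one
Product: 19 (S)-5-hydroxy-2-[4-hydroxy-3-(methoxymethoxy)-5-(3-methylbut-2-enyl)phenyl]-7-(methoxymethoxy)-8-(3-methylbut-2-enyl)chroman-4-one, via ring B ortho-dienone 15 (not isolated), via 5'-prenylphenol 16 (not isolated), via C6 dienone 17 (not isolated), via C8 dienone 18 (not isolated)
Conditions: Eu(fod)3 (15 mol %), NaHCO3 (solid, 1 equiv), PhCl, 85 °C, Ar
Reagents that add atoms: none
Why: Eu(fod)3, an oxophilic and nearly neutral Lewis acid of trivalent europium, binds the C4 carbonyl together with O5 and so accelerates the aromatic Claisen shift of the 5-O-prenyl ether, which can only go to C6 because the other ortho carbon C4a is a ring-fusion atom, giving dienone 17 with the allyl unit inverted to 1,1-dimethylallyl. The strained C6–CMe2 bond of 17, squeezed between C5=O and the 7-OMOM group, then migrates by a Cope shift across C7=C8 to dienone 18, and tautomerisation restores ring A with a normal prenyl group on C8 and a chelated 5-OH. The tertiary 4'-O-(1,1-dimethylallyl) ether is the more labile of the two and should rearrange first, through 15 to phenol 16; a shift to C3' would give a dienone that cannot rearomatise because that carbon bears OMOM and simply reverts, so the group ends on C5', again inverted to prenyl. Both events belong to known reaction types, the lanthanide-catalysed para-Claisen–Cope rearrangement of 5-O-prenylflavonoids and the ortho-Claisen rearrangement of aryl 1,1-dimethylallyl ethers, here run in one flask. No ring is closed and no lasting stereocentre is formed, since the sp3 carbons created in 15, 17 and 18 vanish on enolisation and C2 is a spectator that should hold in the absence of Brønsted acid or soluble base. The selectivity required is C8 over C6, which depends on the Cope step outrunning proton loss from C6 of 17 and is secured by the aprotic medium, the steric compression at C6 and the europium chelate that keeps the C5 oxygen in its keto form.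

Step 10
Reactants: 19 (S)-5-hydroxy-2-[4-hydroxy-3-(methoxymethoxy)-5-(3-methylbut-2-enyl)phenyl]-7-(methoxymethoxy)-8-(3-methylbut-2-enyl)chroman-4-one
Product: 20 (S)-2-[3,4-dihydroxy-5-(3-methylbut-2-enyl)phenyl]-5,7-dihydroxy-8-(3-methylbut-2-enyl)chroman-4-one (target)
Conditions: conc. HCl (catalytic, about 0.5 M) in MeOH, 40 °C, Ar
Reagents that add atoms: none
Why: In this acid-catalysed transacetalisation (MOM cleavage) methanol accepts the methoxymethyl units, and at this acidity and temperature the aryl acetals should ionise much faster than the trisubstituted alkenes are protonated or ring C opens, so both prenyl groups and C2 are expected to survive.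

Compound list
1 | 5,7-dihydroxy-4H-chromen-4-one | O=c1ccoc2cc(O)cc(O)c12 | starting material
2 | 5-hydroxy-7-(methoxymethoxy)-4H-chromen-4-one | O=c1ccoc2cc(OCOC)cc(O)c12 | intermediate
3 | prenyl bromide (1-bromo-3-methylbut-2-ene) | CC(C)=CCBr | starting material
4 | 7-(methoxymethoxy)-5-(3-methylbut-2-enyloxy)-4H-chromen-4-one | O=c1ccoc2cc(OCOC)cc(OCC=C(C)C)c12 | intermediate
5 | catechol (benzene-1,2-diol) | Oc1ccccc1O | starting material
6 | 2-(methoxymethoxy)phenol | COCOc1ccccc1O | intermediate
7 | 4-bromo-2-(methoxymethoxy)phenol | COCOc1cc(Br)ccc1O | intermediate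
8 | 3-chloro-3-methylbut-1-yne | C#CC(C)(C)Cl | starting material
9 | 4-bromo-2-(methoxymethoxy)-1-(2-methylbut-3-yn-2-yloxy)benzene | C#CC(C)(C)Oc1ccc(Br)cc1OCOC | intermediate
10 | 4-bromo-2-(methoxymethoxy)-1-(2-methylbut-3-en-2-yloxy)benzene | C=CC(C)(C)Oc1ccc(Br)cc1OCOC | intermediate
11 | [3-(methoxymethoxy)-4-(2-methylbut-3-en-2-yloxy)phenyl]lithium | C=CC(C)(C)Oc1ccc([Li])cc1OCOC | intermediate
12 | lithium [3-(methoxymethoxy)-4-(2-methylbut-3-en-2-yloxy)phenyl]triisopropoxyborate | [Li+].C=CC(C)(C)Oc1ccc([B-](OC(C)C)(OC(C)C)OC(C)C)cc1OCOC | intermediate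
13 | [3-(methoxymethoxy)-4-(2-methylbut-3-en-2-yloxy)phenyl]boronic acid | C=CC(C)(C)Oc1ccc(B(O)O)cc1OCOC | intermediate
14 | (S)-7-(methoxymethoxy)-2-[3-(methoxymethoxy)-4-(2-methylbut-3-en-2-yloxy)phenyl]-5-(3-methylbut-2-enyloxy)chroman-4-one | C=CC(C)(C)Oc1ccc([C@@H]2CC(=O)c3c(OCC=C(C)C)cc(OCOC)cc3O2)cc1OCOC | intermediate
15 | ring B ortho-dienone: (2S)-flavanone of 14 in which ring B is a cyclohexa-2,4-dienone with C4'=O and an sp3 C5' bearing H and prenyl (C5' unassigned) | O=C1C(OCOC)=CC([C@@H]2CC(=O)c3c(OCC=C(C)C)cc(OCOC)cc3O2)=CC1CC=C(C)C | intermediate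
16 | (S)-2-[4-hydroxy-3-(methoxymethoxy)-5-(3-methylbut-2-enyl)phenyl]-7-(methoxymethoxy)-5-(3-methylbut-2-enyloxy)chroman-4-one | CC(C)=CCc1cc([C@@H]2CC(=O)c3c(OCC=C(C)C)cc(OCOC)cc3O2)cc(OCOC)c1O | intermediate
17 | C6 dienone: (2S)-2-aryl-7-(methoxymethoxy)-6-(2-methylbut-3-en-2-yl)-2,3-dihydrochromene-4,5(6H)-dione, aryl as in 16 (C6 unassigned) | CC(C)=CCc1cc([C@@H]2CC(=O)C3=C(O2)C=C(OCOC)C(C(C)(C)C=C)C3=O)cc(OCOC)c1O | intermediate
18 | C8 dienone: (2S)-2-aryl-7-(methoxymethoxy)-8-(3-methylbut-2-enyl)-2,3-dihydrochromene-4,5(8H)-dione, aryl as in 16 (C8 unassigned) | CC(C)=CCc1cc([C@@H]2CC(=O)C3=C(O2)C(CC=C(C)C)C(OCOC)=CC3=O)cc(OCOC)c1O | intermediate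
19 | (S)-5-hydroxy-2-[4-hydroxy-3-(methoxymethoxy)-5-(3-methylbut-2-enyl)phenyl]-7-(methoxymethoxy)-8-(3-methylbut-2-enyl)chroman-4-one | CC(C)=CCc1cc([C@@H]2CC(=O)c3c(O)cc(OCOC)c(CC=C(C)C)c3O2)cc(OCOC)c1O | intermediate
20 | (S)-2-[3,4-dihydroxy-5-(3-methylbut-2-enyl)phenyl]-5,7-dihydroxy-8-(3-methylbut-2-enyl)chroman-4-one | CC(C)=CCc1cc([C@@H]2CC(=O)c3c(O)cc(O)c(CC=C(C)C)c3O2)cc(O)c1O | target

Total step count: 10
Longest linear sequence: 8 steps (steps 3 to 10, from catechol 5)

Steps most likely to fail

**Step 9.**
- What may go wrong: the first dienone may enolise before the Cope shift, which strands the group on C6 in its inverted form.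
- The tertiary ether may also ionise and lose its allyl unit.
- Long heating may slowly racemise C2 through reversible opening of ring C once the 4'-OH is free.
- The fallback sets out from 4 (with 13) and comes back at 19. It separates the two shifts and moves the demanding one to the achiral stage.
- Chromone 4 alone is heated (Eu(fod)3 in PhCl at 85 °C, or N,N-diethylaniline at 190 °C) to 5-hydroxy-7-(methoxymethoxy)-8-(3-methylbut-2-enyl)-4H-chromen-4-one F1. At this stage forcing conditions and separation of regioisomers put no stereocentre or tertiary ether at stake.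
- F1, whose chelated 5-OH tolerates the aqueous rhodium medium, takes up 13 under the conditions of step 8. This gives (S)-5-hydroxy-7-(methoxymethoxy)-2-[3-(methoxymethoxy)-4-(2-methylbut-3-en-2-yloxy)phenyl]-8-(3-methylbut-2-enyl)chroman-4-one F2.
- A short, mild ortho-Claisen shift of the ring B ether alone (toluene, 100 °C) then leads to 19.

**Step 8.**
- What may go wrong: insertion into the electron-rich 5,7-dialkoxychromone may be sluggish, so that protodeboronation outruns transmetalation.
- β-Aryloxide loss from the rhodium enolate may open ring C, or facial selectivity may be poor.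
- The fallback sets out from 10 and 4 and comes back at 14. It replaces the conjugate addition by a chalcone closure and takes enantiopurity from a resolution with recycling.
- Bromide 10 is lithiated to 11 and quenched with DMF to give 3-(methoxymethoxy)-4-(2-methylbut-3-en-2-yloxy)benzaldehyde F3.
- Chromone 4 is opened with aqueous KOH in EtOH, which expels C2 as formate and leaves 1-[2-hydroxy-4-(methoxymethoxy)-6-(3-methylbut-2-enyloxy)phenyl]ethanone F4.
- Claisen–Schmidt condensation (KOH, EtOH, rt) joins the two to the (E)-2'-hydroxychalcone F5.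
- NaOAc in EtOH at 60 °C closes ring C by oxa-Michael addition to the racemic flavanone F6.
- Preparative chromatography on an amylose tris(3,5-dimethylphenylcarbamate) phase delivers 14. The (R)-antipode F7 is returned to the NaOAc equilibration and recycled.

**Step 10.**
- What may go wrong: the prenyl alkenes may be protonated and captured by the neighbouring O7 or O4' (chroman closure).
- Methanol may add across the alkenes, or acid may open ring C with erosion of enantiopurity.
- The fallback sets out from 19 and comes back at 20. It gives up Brønsted-acid solvolysis for a thiol-trapped Lewis-acid cleavage.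
- ZnBr2 and n-PrSH in CH2Cl2 at 0 °C activate each acetal oxygen, and the soft nucleophile carries off the methoxymethyl unit as a sulfide within minutes. The medium is aprotic, so no proton source able to attack the alkenes is present. No new compound arises on this path (F0).

Further compounds
F1 | step 9 | 5-hydroxy-7-(methoxymethoxy)-8-(3-methylbut-2-enyl)-4H-chromen-4-one | O=c1ccoc2c(CC=C(C)C)c(OCOC)cc(O)c12
F2 | step 9 | (S)-5-hydroxy-7-(methoxymethoxy)-2-[3-(methoxymethoxy)-4-(2-methylbut-3-en-2-yloxy)phenyl]-8-(3-methylbut-2-enyl)chroman-4-one | C=CC(C)(C)Oc1ccc([C@@H]2CC(=O)c3c(O)cc(OCOC)c(CC=C(C)C)c3O2)cc1OCOC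
F3 | step 8 | 3-(methoxymethoxy)-4-(2-methylbut-3-en-2-yloxy)benzaldehyde | C=CC(C)(C)Oc1ccc(C=O)cc1OCOC
F4 | step 8 | 1-[2-hydroxy-4-(methoxymethoxy)-6-(3-methylbut-2-enyloxy)phenyl]ethanone | CC(=O)c1c(O)cc(OCOC)cc1OCC=C(C)C
F5 | step 8 | (E)-1-[2-hydroxy-4-(methoxymethoxy)-6-(3-methylbut-2-enyloxy)phenyl]-3-[3-(methoxymethoxy)-4-(2-methylbut-3-en-2-yloxy)phenyl]prop-2-en-1-one | C=CC(C)(C)Oc1ccc(/C=C/C(=O)c2c(O)cc(OCOC)cc2OCC=C(C)C)cc1OCOC
F6 | step 8 | racemic 7-(methoxymethoxy)-2-[3-(methoxymethoxy)-4-(2-methylbut-3-en-2-yloxy)phenyl]-5-(3-methylbut-2-enyloxy)chroman-4-one | C=CC(C)(C)Oc1ccc(C2CC(=O)c3c(OCC=C(C)C)cc(OCOC)cc3O2)cc1OCOC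
F7 | step 8 | (R)-7-(methoxymethoxy)-2-[3-(methoxymethoxy)-4-(2-methylbut-3-en-2-yloxy)phenyl]-5-(3-methylbut-2-enyloxy)chroman-4-one | C=CC(C)(C)Oc1ccc([C@H]2CC(=O)c3c(OCC=C(C)C)cc(OCOC)cc3O2)cc1OCOC
F0 | step 10 | none | none
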